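The constants used here were drawn at random within sensible limits; the rest is arithmetic.

The flask was tabled.

substrate 0.15 M; acid 4.50 mM; time 40 min

    substrate + acid → weak acid + acid + product (k1 = 12 M⁻¹ min⁻¹)
    weak acid ⇌ conjugate base + acid, settled at all times (K2 = 1.0 × 10⁻⁷ M)
    substrate → weak acid + product (k3 = 1.9 × 10⁻⁴ min⁻¹)
    substrate + weak acid ⇌ idle adduct, settled at all times (K4 = 750 M⁻¹)
    weak acid → by-product carried off (k5 = 0.044 min⁻¹)

- acid is the free proton; pH is minus the decimal logarithm of its molar concentration
- what is said of weak acid includes idle adduct
- what has gone from substrate into another species counts as reacted, even if it can come back
- run time (flask): 40 min

* part of the substrate that has reacted at 40 min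
* pH of the solution at 40 min

The first speaker compared rates at the start. Acid-catalysed turnover has a pseudo-first-order constant k′, the rate constant times the acid, here 0.0540 min⁻¹, and it outruns the uncatalysed step by a factor of 280. She set that step aside. Turnover returns its acid and the dissociation constant is far smaller than the acid charged, so she held k′ steady.

The second speaker followed the weak acid. The binding constant times the substrate charged is 110, far above one, so he had each turnover take two substrates from the free pool, one to product and one into adduct. Free substrate then falls at 0.108 min⁻¹, reaching 1.33% at 40 min.

I objected that this comparison drifts. Free weak acid has a half-life of 16 min against carry-off, shorter than the run, so adduct hands substrate back. Towards the end of the run I expected weak acid made to come close to weak acid carried off. Taking adduct as about half of the charge, that balance puts free substrate at 6.02%, a passing level and not an end point. I named this the balance level: the share of the charge free at the moment formation of weak acid equals its carry-off, with adduct at half of the charge. It lies above the second speaker's figure, and I took it as my estimate for the end of the run, committing to 94.0% reacted, with the pH that of the acid charged.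

The forecast gave 94.6% and pH 2.35, “counting adduct-bound substrate as reacted”.

The simulation gave 94.8% and pH 2.35, both forecast values inside their margins.

In the flask, free substrate stood at 5.19% against the balance level of 6.02%, with adduct at 41.2%, less than the share I had assumed. With the constants and the acid held, the balance level falls as the inverse square root of the charge, so the neighbour charged with 0.38 M of substrate has a balance level of 3.78%, an estimate of 96.2% reacted. That neighbour ended with 3.7% of its charged substrate free and 96.3% reacted.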